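**Retrosynthetic overview**

1. Feature: the C4 hydroxyl of ring A (C1 CH2OH, C2 Br, C3 ether O, C4 OH, C5 Br, C6 H) and the C2' hydroxymethyl carbon of ring B (C1' ether O, C2' CH2OH, C3' H, C4' Br, C5' and C6' OH) both lie ortho to the diaryl ether oxygen. They can therefore be joined as an ester, which maps the target onto a depsidone (dibenzo[b,e][1,4]dioxepin-11-one).
2. Late stage: both CH2OH groups come from methyl esters, the catechol from two methyl ethers, and Br at C5 and C4' from bromination ortho to the C4 hydroxyl and the C5' oxygen. The diester phenol comes from methanolysis of the depsidone lactone.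
3. Key disconnection: the O–C3 ether bond, closed by copper-mediated attack of the C1' phenoxide of a depside on the C3 iodide of ring A.
4. Depside: ester of 2-hydroxy-3,4-dimethoxybenzoic acid with methyl 2-bromo-4-hydroxy-3-iodobenzoate. The latter comes from methyl 3-iodo-4-methoxybenzoate by C2 magnesiation/bromination and O-demethylation.
5. Ring order: both benzene rings are purchased. The only ring formed is the seven-membered dioxepinone ring (step 4), and it is opened again in step 5.

Key step: step 4

Remark on the chemistry: the target has no stereocentre. The locants C1–C6 (ring A) and C1'–C6' (ring B) defined above are used for every intermediate.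

**Route**

Step 1
Reactants: 1 methyl 3-iodo-4-methoxybenzoate
Product: 3 methyl 2-bromo-3-iodo-4-methoxybenzoate, via C2 arylmagnesium chloride 2 (not isolated)
Conditions: TMPMgCl·LiCl (1.2 equiv), THF, −20 °C, 3 h; then BrCl2C–CCl2Br (1.3 equiv), −20 °C → rt
Reagents that add atoms: 1,2-dibromo-1,1,2,2-tetrachloroethane, BrC(Cl)(Cl)C(Cl)(Cl)Br (Br at C2 of 3); TMPMgCl·LiCl, CC1(C)CCCC(C)(C)N1[Mg]Cl.[Li+].[Cl-] (MgCl in intermediate 2 only)
Why: Directed ortho-magnesiation with the Knochel–Hauser base should take place at C2–H, which is guided by the ester carbonyl and acidified by the neighbouring iodine; the amide base cannot undergo iodine–magnesium exchange, the cold arylmagnesium 2 should not lose MgClI to an aryne, and the dibromide transfers electrophilic bromine to the C–Mg bond.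

Step 2
Reactants: 3 methyl 2-bromo-3-iodo-4-methoxybenzoate
Product: 4 methyl 2-bromo-4-hydroxy-3-iodobenzoate
Conditions: BBr3 (2.5 equiv), CH2Cl2, −78 → 0 °C; then MeOH, aq. NaHCO3
Reagents that add atoms: none
Why: Lewis-acid ether cleavage (BBr3 O-demethylation) should remove the C4 methyl group by boron coordination and SN2 attack of bromide, while the methyl ester and both aryl halides survive at or below 0 °C.

Step 3
Reactants: 4 methyl 2-bromo-4-hydroxy-3-iodobenzoate; 5 2-hydroxy-3,4-dimethoxybenzoic acid
Product: 7 methyl 2-bromo-4-[(2-hydroxy-3,4-dimethoxybenzoyl)oxy]-3-iodobenzoate, via aroyl trifluoroacetate mixed anhydride 6 (not isolated)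
Conditions: (CF3CO)2O (2.5 equiv), toluene, 0 °C → rt; aq. NaHCO3 wash
Reagents that add atoms: trifluoroacetic anhydride, O=C(OC(=O)C(F)(F)F)C(F)(F)F (its CF3CO group is carried only by intermediate 6; none of its atoms stays in 7)
Why: Mixed-anhydride esterification (trifluoroacetic anhydride depside coupling) should work because the electron-rich acid forms the acyl trifluoroacetate 6, which transfers its aroyl group to the phenol 4; the hydrogen-bonded 2-hydroxyl is a poor nucleophile and any aryl trifluoroacetate is cleaved in the bicarbonate wash.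

Step 4
Reactants: 7 methyl 2-bromo-4-[(2-hydroxy-3,4-dimethoxybenzoyl)oxy]-3-iodobenzoate
Product: 8 methyl 6-bromo-3,4-dimethoxy-11-oxo-11H-dibenzo[b,e][1,4]dioxepine-7-carboxylate (depsidone; ring A C2 Br and C1 CO2CH3, ring B C5' and C6' OCH3)
Conditions: CuI (0.2 equiv), N,N-dimethylglycine (0.6 equiv), Cs2CO3 (2.0 equiv), 1,4-dioxane (0.01 M), 80 °C, argon
Reagents that add atoms: none
Why: The caesium phenoxide of the C1' hydroxyl binds the N,N-dimethylglycine-ligated monovalent copper, the C3–I bond of ring A adds oxidatively to give a trivalent aryl(aryloxy)copper held in an eight-membered chelate, and C–O reductive elimination forms the O–C3 bond and returns CuI. The closest known reaction is the ligand-accelerated Ullmann diaryl ether coupling in its intramolecular form, as used to convert 2-haloaryl salicylates (depsides) into depsidones. The one ring formed, the seven-membered lactone ring (ether O, C3, C4, ester O, C=O, C2', C1'), closes by ring-forming reductive elimination at an sp2 carbon across the ester tether, which turns a coupling of two doubly ortho-flanked partners into a cyclisation; no stereocentre arises. The step needs site selectivity for C3–I over C2–Br, which the faster oxidative addition of the iodide and the geometry secure, because C2 is meta to the anchoring C4 oxygen and cannot be spanned by the salicylate arm. It must also outrun base-induced Smiles migration (ipso attack of the phenoxide at C4 through a six-membered spiro intermediate) and intermolecular coupling; copper binding of the phenoxide, the poorly ionising solvent, the mild carbonate base at 80 °C and high dilution favour the ring closure.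

Step 5
Reactants: 8 methyl 6-bromo-3,4-dimethoxy-11-oxo-11H-dibenzo[b,e][1,4]dioxepine-7-carboxylate
Product: 9 methyl 2-bromo-3-[2,3-dimethoxy-6-(methoxycarbonyl)phenoxy]-4-hydroxybenzoate
Conditions: NaOCH3 (1.5 equiv), CH3OH/THF, 0 °C → rt; then 1 M HCl
Reagents that add atoms: sodium methoxide, [Na+].[O-]C (the OCH3 of the new ring B ester)
Why: Transesterification (lactone methanolysis) should open only the aryl ester of the seven-membered lactone, which is far more electrophilic than an alkyl benzoate and releases a stabilised phenoxide, whereas exchange at the C1 methyl ester is degenerate.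

Step 6
Reactants: 9 methyl 2-bromo-3-[2,3-dimethoxy-6-(methoxycarbonyl)phenoxy]-4-hydroxybenzoate
Product: 10 methyl 2,5-dibromo-3-[4-bromo-2,3-dimethoxy-6-(methoxycarbonyl)phenoxy]-4-hydroxybenzoate
Conditions: NBS (2.2 equiv), MeCN, 0 → 40 °C
Reagents that add atoms: N-bromosuccinimide, O=C1CCC(=O)N1Br
Why: Electrophilic aromatic bromination should go on ring A to C5, the only open position ortho to the free C4 phenol, and on ring B to C4', which is ortho to the C5' methoxy, para to the ether oxygen and meta to the ester, whereas C3' is ortho to the ester and activated only by the twisted C6' methoxy.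

Step 7
Reactants: 10 methyl 2,5-dibromo-3-[4-bromo-2,3-dimethoxy-6-(methoxycarbonyl)phenoxy]-4-hydroxybenzoate
Product: 11 methyl 2,5-dibromo-3-[4-bromo-2,3-dihydroxy-6-(methoxycarbonyl)phenoxy]-4-hydroxybenzoate
Conditions: BBr3 (6 equiv), CH2Cl2, −78 → 0 °C; then MeOH, water
Reagents that add atoms: none
Why: BBr3 O-demethylation should cleave the two aryl methyl ethers at C5' and C6' to the catechol, while the diaryl ether, the aryl bromides and the methyl esters are stable to the reagent at or below 0 °C.

Step 8
Reactants: 11 methyl 2,5-dibromo-3-[4-bromo-2,3-dihydroxy-6-(methoxycarbonyl)phenoxy]-4-hydroxybenzoate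
Product: 12 6-bromo-3-[2,5-dibromo-6-hydroxy-3-(hydroxymethyl)phenoxy]-4-(hydroxymethyl)benzene-1,2-diol (CNP0104332.0)
Conditions: (i-Bu)2AlH (10 equiv), THF, −78 °C → rt; aq. potassium sodium tartrate, pH 5–6
Reagents that add atoms: none
Why: Ester reduction with excess (i-Bu)2AlH should first convert the three phenols into aluminium phenoxides and then reduce both methyl esters through the aldehydes to the benzylic alcohols, the aryl bromides and the diaryl ether being inert to this hydride.

**Compound list**

1 | methyl 3-iodo-4-methoxybenzoate | COC(=O)c1ccc(OC)c(I)c1 | starting material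
2 | [2-iodo-3-methoxy-6-(methoxycarbonyl)phenyl]magnesium chloride (LiCl complex, not isolated) | COC(=O)c1ccc(OC)c(I)c1[Mg]Cl | intermediate
3 | methyl 2-bromo-3-iodo-4-methoxybenzoate | COC(=O)c1ccc(OC)c(I)c1Br | intermediate
4 | methyl 2-bromo-4-hydroxy-3-iodobenzoate | COC(=O)c1ccc(O)c(I)c1Br | intermediate
5 | 2-hydroxy-3,4-dimethoxybenzoic acid | COc1ccc(C(=O)O)c(O)c1OC | starting material
6 | 2-hydroxy-3,4-dimethoxybenzoic trifluoroacetic anhydride (not isolated) | COc1ccc(C(=O)OC(=O)C(F)(F)F)c(O)c1OC | intermediate
7 | methyl 2-bromo-4-[(2-hydroxy-3,4-dimethoxybenzoyl)oxy]-3-iodobenzoate (depside) | COC(=O)c1ccc(OC(=O)c2ccc(OC)c(OC)c2O)c(I)c1Br | intermediate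
8 | methyl 6-bromo-3,4-dimethoxy-11-oxo-11H-dibenzo[b,e][1,4]dioxepine-7-carboxylate (depsidone) | COC(=O)c1ccc2OC(=O)c3ccc(OC)c(OC)c3Oc2c1Br | intermediate
9 | methyl 2-bromo-3-[2,3-dimethoxy-6-(methoxycarbonyl)phenoxy]-4-hydroxybenzoate | COC(=O)c1ccc(O)c(Oc2c(C(=O)OC)ccc(OC)c2OC)c1Br | intermediate
10 | methyl 2,5-dibromo-3-[4-bromo-2,3-dimethoxy-6-(methoxycarbonyl)phenoxy]-4-hydroxybenzoate | COC(=O)c1cc(Br)c(O)c(Oc2c(C(=O)OC)cc(Br)c(OC)c2OC)c1Br | intermediate
11 | methyl 2,5-dibromo-3-[4-bromo-2,3-dihydroxy-6-(methoxycarbonyl)phenoxy]-4-hydroxybenzoate | COC(=O)c1cc(Br)c(O)c(Oc2c(C(=O)OC)cc(Br)c(O)c2O)c1Br | intermediate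
12 | 6-bromo-3-[2,5-dibromo-6-hydroxy-3-(hydroxymethyl)phenoxy]-4-(hydroxymethyl)benzene-1,2-diol | OCc1cc(Br)c(O)c(Oc2c(CO)cc(Br)c(O)c2O)c1Br | target

**Step count**

Total steps: 8. Longest linear sequence: 8 steps (from 1; acid 5 enters at step 3).

**Steps most likely to fail**

Step 4 (key step). The tethered closure may lose to Smiles migration of the ring A aryl group from the ester oxygen to the phenoxide, to cleavage of the activated aryl ester by base, or to intermolecular coupling that gives oligomers. The fallback makes the ether without the tether, by metal-free O-arylation with a diaryliodonium salt, which tolerates two ortho substituents on each partner.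
- It sets out from 3. Oxidation of its iodine to the trivalent state (mCPBA, TsOH·H2O, MeCN) and capture by 1,3,5-trimethoxybenzene should give [2-bromo-6-methoxy-3-(methoxycarbonyl)phenyl](2,4,6-trimethoxyphenyl)iodonium 4-methylbenzenesulfonate F1.
- Acid 5 is esterified (CH3OH, H2SO4, reflux) to methyl 2-hydroxy-3,4-dimethoxybenzoate F2.
- The phenoxide of F2 is arylated by F1 (K2CO3, toluene, 80 °C; the trimethoxyphenyl group stays on iodine) to methyl 2-bromo-3-[2,3-dimethoxy-6-(methoxycarbonyl)phenoxy]-4-methoxybenzoate F3.
- BBr3 (CH2Cl2, −78 → 0 °C) removes all three O-methyl groups to give methyl 2-bromo-3-[2,3-dihydroxy-6-(methoxycarbonyl)phenoxy]-4-hydroxybenzoate F4.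
- NBS (2 equiv, MeCN, 0 °C) brominates C5 and C4', and the route is rejoined at 11.

Step 1. Deprotonation may go to C6 instead of the hindered C2, or the ortho-iodo arylmagnesium may eliminate MgClI to an aryne before it is trapped. The fallback builds ring A from an arene that already carries both halogens, so that no metalation next to iodine is needed.
- It does not set out from a numbered compound but from purchased 1-bromo-2-iodo-3-methoxybenzene F5.
- Rieche formylation (Cl2CHOCH3, TiCl4, CH2Cl2, 0 °C) para to the methoxy group should give 2-bromo-3-iodo-4-methoxybenzaldehyde F6.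
- Pinnick oxidation (NaClO2, NaH2PO4, 2-methylbut-2-ene, t-BuOH/H2O) should give 2-bromo-3-iodo-4-methoxybenzoic acid F7.
- Methylation (CH3I, K2CO3, DMF) gives the methyl ester, which is 3, where the route is rejoined.

Step 8. The ring A ester may be reduced incompletely because its para aluminium phenoxide deactivates the carbonyl, the aluminium polyphenoxides may precipitate, and the para-hydroxybenzylic alcohol may ionise to a quinone methide on work-up. The fallback masks the phenols before the reduction.
- It sets out from 11. Silylation (TBSOTf, 2,6-lutidine, CH2Cl2, 0 °C) should give the tris(tert-butyldimethylsilyl) ether of 11, F8.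
- Reduction ((i-Bu)2AlH, CH2Cl2, −78 °C) should give the tris(tert-butyldimethylsilyl) ether of 12, F9.
- Desilylation (Et3N·3HF, THF, rt) releases the phenols under nearly neutral conditions and comes back to the route at 12.

**Further compounds**

F1 | step 4 | [2-bromo-6-methoxy-3-(methoxycarbonyl)phenyl](2,4,6-trimethoxyphenyl)iodonium 4-methylbenzenesulfonate | COC(=O)c1ccc(OC)c([I+]c2c(OC)cc(OC)cc2OC)c1Br.Cc1ccc(S(=O)(=O)[O-])cc1
F2 | step 4 | methyl 2-hydroxy-3,4-dimethoxybenzoate | COC(=O)c1ccc(OC)c(OC)c1O
F3 | step 4 | methyl 2-bromo-3-[2,3-dimethoxy-6-(methoxycarbonyl)phenoxy]-4-methoxybenzoate | COC(=O)c1ccc(OC)c(Oc2c(C(=O)OC)ccc(OC)c2OC)c1Br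
F4 | step 4 | methyl 2-bromo-3-[2,3-dihydroxy-6-(methoxycarbonyl)phenoxy]-4-hydroxybenzoate | COC(=O)c1ccc(O)c(Oc2c(C(=O)OC)ccc(O)c2O)c1Br
F5 | step 1 | 1-bromo-2-iodo-3-methoxybenzene (purchased) | COc1cccc(Br)c1I
F6 | step 1 | 2-bromo-3-iodo-4-methoxybenzaldehyde | COc1ccc(C=O)c(Br)c1I
F7 | step 1 | 2-bromo-3-iodo-4-methoxybenzoic acid | COc1ccc(C(=O)O)c(Br)c1I
F8 | step 8 | methyl 2,5-dibromo-3-[4-bromo-2,3-bis(tert-butyldimethylsilyloxy)-6-(methoxycarbonyl)phenoxy]-4-(tert-butyldimethylsilyloxy)benzoate | COC(=O)c1cc(Br)c(O[Si](C)(C)C(C)(C)C)c(Oc2c(C(=O)OC)cc(Br)c(O[Si](C)(C)C(C)(C)C)c2O[Si](C)(C)C(C)(C)C)c1Br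
F9 | step 8 | {2,5-dibromo-3-[4-bromo-2,3-bis(tert-butyldimethylsilyloxy)-6-(hydroxymethyl)phenoxy]-4-(tert-butyldimethylsilyloxy)phenyl}methanol | OCc1cc(Br)c(O[Si](C)(C)C(C)(C)C)c(Oc2c(CO)cc(Br)c(O[Si](C)(C)C(C)(C)C)c2O[Si](C)(C)C(C)(C)C)c1Br
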